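**Strategy**

The cyclohexene ring (target numbering: C1, C2 and C4 carry CO2H, C3 the aryl group, C5=C6 the alkene, C6 the side chain) is cut at C1–C2 and C5=C6. C1 is α to its own carboxyl but β to a formyl group placed on C6, so the succinate bond C1–C2 becomes a Michael addition. One amine-catalysed domino Michael/aldol condensation joins a malonate-aldehyde (C2–C5) to allyl 4-oxobut-2-enoate (C1, C6), closes the ring, creates the C5=C6 alkene and sets C1. C3 and C4 come from an earlier organocatalytic Michael addition; C2 is set in the final decarboxylation. The formyl group then grows into the propenoate ester.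

Key step: step 6

Remark: ring atoms are named throughout by the target numbering given above; the target is read as the (1R,2R,3S,4R) ring isomer with the (R)-lactate (bought as (R)-danshensu), and the (R)-catalyst in steps 3 and 6 is chosen from the usual steric shielding model of diarylprolinol silyl ethers.

**Route**

Step 1
Reactants: 1 3,4-dihydroxybenzaldehyde
Product: 2 3,4-bis(allyloxy)benzaldehyde
Conditions: allyl bromide (2.5 equiv), K2CO3, DMF, 60 °C
Reagents that add atoms: allyl bromide, C=CCBr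
Why: Williamson ether synthesis, in which both phenoxides are alkylated by the reactive allylic bromide under carbonate base while the aldehyde is inert.

Step 2
Reactants: 2 3,4-bis(allyloxy)benzaldehyde; 3 diallyl malonate
Product: 4 diallyl 2-[3,4-bis(allyloxy)benzylidene]malonate
Conditions: piperidine (cat.), AcOH (cat.), toluene, reflux, azeotropic removal of water
Reagents that add atoms: none
Why: Knoevenagel condensation of the non-enolisable aryl aldehyde with the malonate, driven by removal of water; no stereocentre arises because the two ester groups are identical.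

Step 3
Reactants: 4 diallyl 2-[3,4-bis(allyloxy)benzylidene]malonate; 5 3-[(tert-butyldimethylsilyl)oxy]propanal
Product: 6 diallyl 2-[(1S,2R)-1-[3,4-bis(allyloxy)phenyl]-3-[(tert-butyldimethylsilyl)oxy]-2-formylpropyl]malonate
Conditions: (R)-α,α-diphenylprolinol trimethylsilyl ether (20 mol %), 5 (3 equiv), CHCl3, 4 °C to rt
Reagents that add atoms: none
Why: Enamine-catalysed Michael addition of an aldehyde to an alkylidene malonate, in which the (E)-enamine of 5 attacks the benzylidene carbon through an acyclic synclinal transition state on the face left open by the diphenyl(silyloxy)methyl group, so that C4 is set by the catalyst and C3 syn to it by the relative topicity known for this catalyst class with nitroalkenes.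

Step 4
Reactants: 7 2,2-dimethoxyacetaldehyde (60 wt % in water); 8 allyl 2-(diethoxyphosphoryl)acetate
Product: 9 allyl (E)-4,4-dimethoxybut-2-enoate
Conditions: K2CO3, H2O/THF, 0 °C to rt
Reagents that add atoms: none
Why: Horner–Wadsworth–Emmons olefination of the non-enolisable glyoxal monoacetal with a stabilised phosphonate anion, which should give the (E)-enoate.

Step 5
Reactants: 9 allyl (E)-4,4-dimethoxybut-2-enoate
Product: 10 allyl (E)-4-oxobut-2-enoate
Conditions: TsOH·H2O (cat.), acetone/H2O, rt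
Reagents that add atoms: water, O
Why: Acid-catalysed acetal hydrolysis releases the conjugated aldehyde, the allyl ester and the (E)-alkene being stable to dilute acid at room temperature.

Step 6
Reactants: 6 diallyl 2-[(1S,2R)-1-[3,4-bis(allyloxy)phenyl]-3-[(tert-butyldimethylsilyl)oxy]-2-formylpropyl]malonate; 10 allyl (E)-4-oxobut-2-enoate
Product: 12 triallyl (2S,5R,6R)-6-[3,4-bis(allyloxy)phenyl]-5-{[(tert-butyldimethylsilyl)oxy]methyl}-3-formylcyclohex-3-ene-1,1,2-tricarboxylate, via acyclic dialdehyde 11 (not isolated)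
Conditions: (R)-α,α-diphenylprolinol trimethylsilyl ether (20 mol %), NaOAc (0.5 equiv), CH2Cl2, 0 °C to rt
Reagents that add atoms: none
Why: The catalyst condenses with enal 10 to an iminium ion whose carbon β to nitrogen (C1, α to the allyl ester) is attacked by the malonate carbon of 6 (C2), and the enamine carbon so formed (C6) adds to the tethered aldehyde (C5) before water is lost and the catalyst is released from the conjugated enal. The closest known reaction type is the amine-catalysed domino Michael/aldol condensation of formyl-tethered malonates or nitroalkanes with enals, which is also the closing pair of events of the three-component aldehyde/nitroalkene/enal cascade. The six-membered ring closes by a 6-(enolexo)-exo-trig aldol addition followed by E1cB dehydration. C1 is set by the catalyst, whose diphenyl(silyloxy)methyl group shields one face of the (E)-iminium ion, so that the (R)-catalyst should place the C1 ester trans to the C3 aryl group, while C3 and C4 are carried over unchanged. The step needs attack at the carbon β to the iminium ion and not β to the ester, which the much stronger iminium activation secures, and enamine formation at the new unbranched CH2CHO arm and not at the α-branched aldehyde of 6, which the steric difference secures; the quaternary C2 carries no stereochemistry at this stage.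

Step 7
Reactants: 13 (R)-3-(3,4-dihydroxyphenyl)lactic acid (danshensu)
Product: 14 allyl (R)-3-[3,4-bis(allyloxy)phenyl]-2-hydroxypropanoate
Conditions: allyl bromide (3.3 equiv), K2CO3, DMF, rt
Reagents that add atoms: allyl bromide, C=CCBr
Why: Carbonate deprotonates only the carboxylic acid and the two phenols, so O-alkylation gives the allyl ester and both aryl allyl ethers while the secondary alcohol stays free and the stereocentre is untouched.

Step 8
Reactants: 14 allyl (R)-3-[3,4-bis(allyloxy)phenyl]-2-hydroxypropanoate; 15 2-(diethoxyphosphoryl)acetic acid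
Product: 16 allyl (R)-3-[3,4-bis(allyloxy)phenyl]-2-{[2-(diethoxyphosphoryl)acetyl]oxy}propanoate
Conditions: EDC·HCl, DMAP (cat.), CH2Cl2, 0 °C to rt
Reagents that add atoms: none
Why: Steglich-type carbodiimide esterification acylates the secondary alcohol under DMAP catalysis without touching the α-stereocentre.

Step 9
Reactants: 12 cyclohexene carbaldehyde from step 6; 16 phosphonate from step 8
Product: 17 triallyl (2S,5R,6R)-3-[(E)-3-({(2R)-1-(allyloxy)-3-[3,4-bis(allyloxy)phenyl]-1-oxopropan-2-yl}oxy)-3-oxoprop-1-en-1-yl]-6-[3,4-bis(allyloxy)phenyl]-5-{[(tert-butyldimethylsilyl)oxy]methyl}cyclohex-3-ene-1,1,2-tricarboxylate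
Conditions: LiCl, iPr2NEt, MeCN, 0 °C to rt
Reagents that add atoms: none
Why: Horner–Wadsworth–Emmons olefination under lithium chloride/amine (Masamune–Roush) conditions should convert the enal into the (E)-dienoate with a base too weak to epimerise C1, C4 or the lactate centre.

Step 10
Reactants: 17 silyl ether from step 9
Product: 18 triallyl (2S,5R,6R)-3-[(E)-3-({(2R)-1-(allyloxy)-3-[3,4-bis(allyloxy)phenyl]-1-oxopropan-2-yl}oxy)-3-oxoprop-1-en-1-yl]-6-[3,4-bis(allyloxy)phenyl]-5-(hydroxymethyl)cyclohex-3-ene-1,1,2-tricarboxylate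
Conditions: HF·pyridine, pyridine/THF, 0 °C to rt
Reagents that add atoms: none
Why: Buffered hydrogen fluoride cleaves the primary silyl ether selectively, the allyl esters, allyl ethers and dienoate being inert to it.

Step 11
Reactants: 18 primary alcohol from step 10
Product: 19 (1R,4S,6R)-4,5,5-tris[(allyloxy)carbonyl]-3-[(E)-3-({(2R)-1-(allyloxy)-3-[3,4-bis(allyloxy)phenyl]-1-oxopropan-2-yl}oxy)-3-oxoprop-1-en-1-yl]-6-[3,4-bis(allyloxy)phenyl]cyclohex-2-ene-1-carboxylic acid
Conditions: TEMPO (20 mol %), PhI(OAc)2 (2.2 equiv), MeCN/H2O, rt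
Reagents that add atoms: water, O
Why: Oxoammonium (TEMPO) oxidation takes the primary alcohol through the aldehyde hydrate to the carboxylic acid under nearly neutral conditions that should leave the α-stereocentre C4, the alkenes and the aryl ethers untouched.

Step 12
Reactants: 19 carboxylic acid from step 11
Product: 21 (1R,2R,3S,4R)-6-[(E)-3-{[(1R)-1-carboxy-2-(3,4-dihydroxyphenyl)ethyl]oxy}-3-oxoprop-1-en-1-yl]-3-(3,4-dihydroxyphenyl)cyclohex-5-ene-1,2,4-tricarboxylic acid (CNP0327643.1), via geminal diacid 20 (not isolated)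
Conditions: Pd(OAc)2 (10 mol %), PPh3 (40 mol %), HCO2H, Et3N, 1,4-dioxane, rt then 100 °C, argon
Reagents that add atoms: none
Why: Zerovalent palladium formed from Pd(OAc)2 and PPh3 ionises all eight allyl groups (Tsuji–Trost) and formate reduces the allyl ligands to propene, the freed geminal diacid on C2 loses carbon dioxide on heating, and the resulting enol is expected to be protonated on C2 anti to the pseudoaxial C1 carboxyl group (held axial by allylic strain with the C6 side chain), which places the C2 carboxyl trans to the aryl group and cis to the C1 carboxyl as in the target.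

**Compound list**

1 | 3,4-dihydroxybenzaldehyde | O=Cc1ccc(O)c(O)c1 | starting material
2 | 3,4-bis(allyloxy)benzaldehyde | O=Cc1ccc(OCC=C)c(OCC=C)c1 | intermediate
3 | diallyl malonate | C=CCOC(=O)CC(=O)OCC=C | starting material
4 | diallyl 2-[3,4-bis(allyloxy)benzylidene]malonate | C=CCOC(=O)C(=Cc1ccc(OCC=C)c(OCC=C)c1)C(=O)OCC=C | intermediate
5 | 3-[(tert-butyldimethylsilyl)oxy]propanal | O=CCCO[Si](C)(C)C(C)(C)C | starting material
6 | diallyl 2-[(1S,2R)-1-[3,4-bis(allyloxy)phenyl]-3-[(tert-butyldimethylsilyl)oxy]-2-formylpropyl]malonate | O=C[C@@H](CO[Si](C)(C)C(C)(C)C)[C@H](c1ccc(OCC=C)c(OCC=C)c1)C(C(=O)OCC=C)C(=O)OCC=C | intermediate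
7 | 2,2-dimethoxyacetaldehyde | COC(OC)C=O | starting material
8 | allyl 2-(diethoxyphosphoryl)acetate | CCOP(=O)(OCC)CC(=O)OCC=C | starting material
9 | allyl (E)-4,4-dimethoxybut-2-enoate | COC(OC)/C=C/C(=O)OCC=C | intermediate
10 | allyl (E)-4-oxobut-2-enoate | O=C/C=C/C(=O)OCC=C | intermediate
11 | triallyl (3S,5R,6R)-5-[3,4-bis(allyloxy)phenyl]-7-[(tert-butyldimethylsilyl)oxy]-6-formyl-1-oxoheptane-3,4,4-tricarboxylate (acyclic dialdehyde, not isolated) | O=C[C@@H](CO[Si](C)(C)C(C)(C)C)[C@H](c1ccc(OCC=C)c(OCC=C)c1)C(C(=O)OCC=C)(C(=O)OCC=C)[C@H](CC=O)C(=O)OCC=C | intermediate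
12 | triallyl (2S,5R,6R)-6-[3,4-bis(allyloxy)phenyl]-5-{[(tert-butyldimethylsilyl)oxy]methyl}-3-formylcyclohex-3-ene-1,1,2-tricarboxylate | O=CC1=C[C@@H](CO[Si](C)(C)C(C)(C)C)[C@H](c2ccc(OCC=C)c(OCC=C)c2)C(C(=O)OCC=C)(C(=O)OCC=C)[C@H]1C(=O)OCC=C | intermediate
13 | (R)-3-(3,4-dihydroxyphenyl)lactic acid (danshensu) | O[C@H](Cc1ccc(O)c(O)c1)C(=O)O | starting material
14 | allyl (R)-3-[3,4-bis(allyloxy)phenyl]-2-hydroxypropanoate | O[C@H](Cc1ccc(OCC=C)c(OCC=C)c1)C(=O)OCC=C | intermediate
15 | 2-(diethoxyphosphoryl)acetic acid | CCOP(=O)(OCC)CC(=O)O | starting material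
16 | allyl (R)-3-[3,4-bis(allyloxy)phenyl]-2-{[2-(diethoxyphosphoryl)acetyl]oxy}propanoate | CCOP(=O)(OCC)CC(=O)O[C@H](Cc1ccc(OCC=C)c(OCC=C)c1)C(=O)OCC=C | intermediate
17 | triallyl (2S,5R,6R)-3-[(E)-3-({(2R)-1-(allyloxy)-3-[3,4-bis(allyloxy)phenyl]-1-oxopropan-2-yl}oxy)-3-oxoprop-1-en-1-yl]-6-[3,4-bis(allyloxy)phenyl]-5-{[(tert-butyldimethylsilyl)oxy]methyl}cyclohex-3-ene-1,1,2-tricarboxylate | O=C(/C=C/C1=C[C@@H](CO[Si](C)(C)C(C)(C)C)[C@H](c2ccc(OCC=C)c(OCC=C)c2)C(C(=O)OCC=C)(C(=O)OCC=C)[C@H]1C(=O)OCC=C)O[C@H](Cc1ccc(OCC=C)c(OCC=C)c1)C(=O)OCC=C | intermediate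
18 | triallyl (2S,5R,6R)-3-[(E)-3-({(2R)-1-(allyloxy)-3-[3,4-bis(allyloxy)phenyl]-1-oxopropan-2-yl}oxy)-3-oxoprop-1-en-1-yl]-6-[3,4-bis(allyloxy)phenyl]-5-(hydroxymethyl)cyclohex-3-ene-1,1,2-tricarboxylate | O=C(/C=C/C1=C[C@@H](CO)[C@H](c2ccc(OCC=C)c(OCC=C)c2)C(C(=O)OCC=C)(C(=O)OCC=C)[C@H]1C(=O)OCC=C)O[C@H](Cc1ccc(OCC=C)c(OCC=C)c1)C(=O)OCC=C | intermediate
19 | (1R,4S,6R)-4,5,5-tris[(allyloxy)carbonyl]-3-[(E)-3-({(2R)-1-(allyloxy)-3-[3,4-bis(allyloxy)phenyl]-1-oxopropan-2-yl}oxy)-3-oxoprop-1-en-1-yl]-6-[3,4-bis(allyloxy)phenyl]cyclohex-2-ene-1-carboxylic acid | O=C(/C=C/C1=C[C@@H](C(=O)O)[C@H](c2ccc(OCC=C)c(OCC=C)c2)C(C(=O)OCC=C)(C(=O)OCC=C)[C@H]1C(=O)OCC=C)O[C@H](Cc1ccc(OCC=C)c(OCC=C)c1)C(=O)OCC=C | intermediate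
20 | (2S,5R,6R)-3-[(E)-3-{[(1R)-1-carboxy-2-(3,4-dihydroxyphenyl)ethyl]oxy}-3-oxoprop-1-en-1-yl]-6-(3,4-dihydroxyphenyl)cyclohex-3-ene-1,1,2,5-tetracarboxylic acid (geminal diacid, not isolated) | O=C(/C=C/C1=C[C@@H](C(=O)O)[C@H](c2ccc(O)c(O)c2)C(C(=O)O)(C(=O)O)[C@H]1C(=O)O)O[C@H](Cc1ccc(O)c(O)c1)C(=O)O | intermediate
21 | (1R,2R,3S,4R)-6-[(E)-3-{[(1R)-1-carboxy-2-(3,4-dihydroxyphenyl)ethyl]oxy}-3-oxoprop-1-en-1-yl]-3-(3,4-dihydroxyphenyl)cyclohex-5-ene-1,2,4-tricarboxylic acid (CNP0327643.1) | O=C(/C=C/C1=C[C@@H](C(=O)O)[C@H](c2ccc(O)c(O)c2)[C@@H](C(=O)O)[C@H]1C(=O)O)O[C@H](Cc1ccc(O)c(O)c1)C(=O)O | target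

**Summary**

Total step count: 12. Longest linear sequence: 8 steps (1, 2, 3, 6, 9, 10, 11, 12).

Steps most likely to fail:

1. Step 6. The intermolecular addition of the hindered tertiary malonate to the iminium ion may be too slow, which would leave room for oligomerisation of the enal, loss of silanol from the β-silyloxy aldehyde and erosion of facial control at C1. The fallback sets out from 6 and separates the two bond formations. The aldehyde is masked with HC(OMe)3 and PPTS in MeOH as the dimethyl acetal F1. Its malonate anion (Cs2CO3 cat., THF, −20 °C) is added to enal 10 at the carbon β to the formyl group, which should give the acetal aldehyde F2 together with its C1 epimer. TsOH in acetone/water then unmasks dialdehyde 11, and dibenzylammonium trifluoroacetate in toluene closes it by the same intramolecular aldol condensation. C1 is then not under catalyst control, so the epimers would be separated or equilibrated with DBU at the stage of the enal. The fallback comes back at 12.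

2. Step 12. Protonation of the enol formed on decarboxylation may occur unselectively or on the wrong face of C2, and the free catechols may degrade during heating. The fallback sets out from 17 and moves the decarboxylation to the fully protected stage. Krapcho dealkoxycarbonylation (LiCl, H2O, DMSO, 130 °C) removes one allyl ester of the geminal pair and gives the monoester F3. As an ester, C2 can be equilibrated with DBU in toluene towards the epimer with the carboxylate trans to the aryl group, and the epimers can be separated by chromatography. Desilylation as in step 10 gives the alcohol F4 and oxidation as in step 11 gives the acid F5. Deallylation with Pd(PPh3)4 and morpholine in THF at room temperature, without a heating stage, comes back at 21.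

3. Step 3. The enamine may add too slowly to the electron-rich benzylidene malonate, with competing β-elimination of silanol from 5 and loss of syn selectivity. The fallback sets out from 2 and builds the same carbon chain in the opposite order. Wittig reaction with (triphenylphosphoranylidene)acetaldehyde gives the cinnamaldehyde F6. Iminium-catalysed Michael addition of diallyl malonate 3 ((R)-α,α-diphenylprolinol trimethylsilyl ether, EtOH) sets C3 and gives the aldehyde F7. Enamine-catalysed α-hydroxymethylation with aqueous formaldehyde ((S)-α,α-diphenylprolinol trimethylsilyl ether, toluene) installs C4 and gives the hydroxy aldehyde F8. Silylation with TBSCl and imidazole comes back at 6.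

**Further compounds**

F1 | step 6 | diallyl 2-[(1S,2R)-1-[3,4-bis(allyloxy)phenyl]-3-[(tert-butyldimethylsilyl)oxy]-2-(dimethoxymethyl)propyl]malonate | COC(OC)[C@@H](CO[Si](C)(C)C(C)(C)C)[C@H](c1ccc(OCC=C)c(OCC=C)c1)C(C(=O)OCC=C)C(=O)OCC=C
F2 | step 6 | triallyl (3S,5R,6R)-5-[3,4-bis(allyloxy)phenyl]-7-[(tert-butyldimethylsilyl)oxy]-6-(dimethoxymethyl)-1-oxoheptane-3,4,4-tricarboxylate | COC(OC)[C@@H](CO[Si](C)(C)C(C)(C)C)[C@H](c1ccc(OCC=C)c(OCC=C)c1)C(C(=O)OCC=C)(C(=O)OCC=C)[C@H](CC=O)C(=O)OCC=C
F3 | step 12 | diallyl (1R,2R,5R,6S)-3-[(E)-3-({(2R)-1-(allyloxy)-3-[3,4-bis(allyloxy)phenyl]-1-oxopropan-2-yl}oxy)-3-oxoprop-1-en-1-yl]-6-[3,4-bis(allyloxy)phenyl]-5-{[(tert-butyldimethylsilyl)oxy]methyl}cyclohex-3-ene-1,2-dicarboxylate | O=C(/C=C/C1=C[C@@H](CO[Si](C)(C)C(C)(C)C)[C@H](c2ccc(OCC=C)c(OCC=C)c2)[C@@H](C(=O)OCC=C)[C@H]1C(=O)OCC=C)O[C@H](Cc1ccc(OCC=C)c(OCC=C)c1)C(=O)OCC=C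
F4 | step 12 | diallyl (1R,2R,5R,6S)-3-[(E)-3-({(2R)-1-(allyloxy)-3-[3,4-bis(allyloxy)phenyl]-1-oxopropan-2-yl}oxy)-3-oxoprop-1-en-1-yl]-6-[3,4-bis(allyloxy)phenyl]-5-(hydroxymethyl)cyclohex-3-ene-1,2-dicarboxylate | O=C(/C=C/C1=C[C@@H](CO)[C@H](c2ccc(OCC=C)c(OCC=C)c2)[C@@H](C(=O)OCC=C)[C@H]1C(=O)OCC=C)O[C@H](Cc1ccc(OCC=C)c(OCC=C)c1)C(=O)OCC=C
F5 | step 12 | (1R,4R,5R,6S)-4,5-bis[(allyloxy)carbonyl]-3-[(E)-3-({(2R)-1-(allyloxy)-3-[3,4-bis(allyloxy)phenyl]-1-oxopropan-2-yl}oxy)-3-oxoprop-1-en-1-yl]-6-[3,4-bis(allyloxy)phenyl]cyclohex-2-ene-1-carboxylic acid | O=C(/C=C/C1=C[C@@H](C(=O)O)[C@H](c2ccc(OCC=C)c(OCC=C)c2)[C@@H](C(=O)OCC=C)[C@H]1C(=O)OCC=C)O[C@H](Cc1ccc(OCC=C)c(OCC=C)c1)C(=O)OCC=C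
F6 | step 3 | (E)-3-[3,4-bis(allyloxy)phenyl]prop-2-enal | O=C/C=C/c1ccc(OCC=C)c(OCC=C)c1
F7 | step 3 | diallyl 2-[(1S)-1-[3,4-bis(allyloxy)phenyl]-3-oxopropyl]malonate | O=CC[C@H](c1ccc(OCC=C)c(OCC=C)c1)C(C(=O)OCC=C)C(=O)OCC=C
F8 | step 3 | diallyl 2-[(1S,2R)-1-[3,4-bis(allyloxy)phenyl]-2-formyl-3-hydroxypropyl]malonate | O=C[C@@H](CO)[C@H](c1ccc(OCC=C)c(OCC=C)c1)C(C(=O)OCC=C)C(=O)OCC=C
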